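- I had to say what the flask would hold at 30 h, so I first asked whether it would still be moving then.

| flask | free monomer | protic impurity | pre-initiator | remark | time |
|---|---|---|---|---|---|
| south-west | 0.90 M | 0.045 M | 45 mM | run made earlier |  |
| south | 0.90 M | 0.045 M | 180 mM | run made earlier |  |
| south-east | 0.90 M | 0.090 M | 90 mM | run made earlier |  |
| flask | 0.90 M | 0.0450 M | 90 mM |  | 30 h |

- south-west (time / h: monomer in chains / %, free monomer / %): 5.00: 8.8, 87.5; 12.0: 16.9, 78.8; 25.0: 21.4, 74.5; 40.0: 25.2, 70.1
- south (time / h: monomer in chains / %, free monomer / %): 5.00: 22.3, 71.8; 12.0: 24.2, 70.2; 25.0: 22.5, 70.4; 40.0: 24.3, 71.4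
- south-east (time / h: monomer in chains / %, free monomer / %): 10.0: 17.6, 72.4; 20.0: 17.9, 72.3; 25.0: 19.7, 69.9; 40.0: 18.1, 71.7

(each reading ± 1 percentage point)

1. average number of monomer units in a chain (chains begun, living or dead) at 30 h
2. part of the free monomer that has reacted at 30 h

- the average divides the monomer in chains by the number of chains begun, living and dead together
- the numbers in the tables scatter with a standard deviation of 1 percentage point
- the earlier runs do not show the number of chains; that part of a forecast is a guess

- First instants: the south-east run's first reading fell short of the charge by 10 percentage points, and its protic impurity was 10.0% of its free monomer. I read this as one free monomer lost per protic impurity, which in the flask means 5.00%.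
- Middle: the pace followed the pre-initiator. At 5.00 h the south-west run, with 45 mM, showed 87.5% free monomer, and the south run, with 180 mM, showed 71.8%.
- The south-east run has the flask's 90 mM, though twice its protic impurity, and it stood at 72.4% after 10.0 h, a third of the flask's time. Its later readings stayed near that level. So I expected the flask to level off well before its reading.
- End: the four south readings average 0.639 M of free monomer.
- I called this level, where chains gain and give back monomer at equal pace, the ceiling. The usual term is equilibrium monomer concentration, and it was the zero of my scale.
- For the flask, the ceiling gave a reacted part of 29.0%. By my reckoning, that left 0.216 M for monomer in chains. The runs do not show the number of chains, so I guessed one per pre-initiator, which gave 2.40 units per chain.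
- The forecast said 2.4 (1.8 to 3.3) and 29% (27.5% to 30.5%), on “a ceiling (equilibrium, about 0.64 M) rather than stalled chains”; the flask gave 2.40 and 29.0%.

    protic impurity + free monomer → quenched substrate (k = 0.290 L mol⁻¹ min⁻¹)
    free monomer + living end → monomer in chains + living end, rate k2*[living end]*[free monomer] (k = 0.0360 L mol⁻¹ min⁻¹)
    pre-initiator → initiator (k = 0.00620 min⁻¹)
    monomer in chains + living end → free monomer + living end, rate k4*[living end] as long as [monomer in chains] is above zero (k = 0.0230 min⁻¹)
    free monomer + initiator → living end + monomer in chains (k = 0.0460 L mol⁻¹ min⁻¹)

- At 30 h the flask held 0.639 M of free monomer, and monomer in chains was made 1.00 times as fast as it was used up, each step taken net. The half-life of free monomer by its conversion into monomer in chains, that step taken alone, was 3.6 h, shorter than 30 h. For a neighbour charged with 1.5 M of free monomer, the ceiling reckons 57.4% reacted; that flask held 0.642 M of free monomer at 30 h, with 57.2% reacted.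

Readings and results are simulated with constants of no real substance.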